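**Slow flasks.** Start from the slowness: after 60.0 min the theta flask holds 41.6% target and the gamma flask 18.1%, with about half of the substrate still there in each (51.1% and 52.2%). Rank the new flasks from these two runs.

the same everywhere: gas 110 mM (held)
- theta: substrate 0.63 M; run made earlier
- gamma: substrate 2.8 M; run made earlier
- teal: substrate 0.50 M; time 1.0 h
- blue: substrate 1.0 M; time 1.0 h
- violet: substrate 2.5 M; time 1.0 h
- red: substrate 1.2 M; time 1.0 h
- ochre: substrate 1.8 M; time 1.0 h

- theta (time / min: target / %, substrate / %): 12.0: 6.6, 91.9; 25.0: 16.2, 78.9; 40.0: 28.5, 66.2; 50.0: 35.5, 57.7; 60.0: 41.6, 51.1
- gamma (time / min: target / %, substrate / %): 12.0: 2.2, 87.6; 25.0: 8.0, 75.4; 40.0: 11.6, 64.9; 50.0: 14.6, 58.0; 60.0: 18.1, 52.2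

(standard deviation of a reading: 0.5 percentage points)

- percent here means substrate units held: one self-condensation product counts as two
- at the start none of partner is dissolved
- the numbers in the tables scatter by 0.5 percentage points (one standard deviation)
- reactions considered so far: substrate + partner -> target; gas <-> partner; 2 substrate -> self-condensation product

1. the flasks by amount of target, in percent of the substrate charged, highest first, at 1.0 h (teal / blue / violet / red / ochre)
2. the amount of target, in percent of the substrate charged of the flask you put first, at 1.0 h
3. the amount of target, in percent of the substrate charged of the flask you put last, at 1.0 h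

**First way.** Convert percent to molar target at 60.0 min: 0.262 M in theta and 0.507 M in gamma. The charge grows by a factor of 4.44, while molar target grows by 1.93. Define the loading exponent as the logarithm of the factor in molar target divided by the logarithm of the factor in starting [substrate], at fixed gas and time; it is an apparent order in substrate. Here it is 0.442.

**Second way.** Repeat this with the target gained between 25.0 min and 60.0 min. That gives 0.382, which parts from the first value. Keep the first, because it covers the whole hour asked and rests on one gamma reading of 18.1%, while the second rests on a gain of 10 percentage points between two readings, each scattered by 0.5 points.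

**The rule.** At fixed gas and time, multiply theta's 41.6% by the charge ratio raised to the exponent minus one. The exponent is below one, so percent falls as the charge rises, and the order follows rising charge: teal, blue, red, ochre, violet. My reckoning gives teal 47.3% and violet 19.3%; the second exponent would give violet 17.7%. Teal's charge lies below theta's 0.63 M, so its value is a short extrapolation.

**The forecast.** The forecast gives teal > blue > red > ochre > violet, with 45.5% first and 19.5% last, since “partner supply is capped and self-condensation grows”, and its first value stands below mine.

**The flasks.**

    substrate + partner → target, rate k1*[substrate]*[partner]^1.5 (k = 35.0 M⁻¹·⁵ h⁻¹)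
    gas ⇌ partner, rate k2*(csat - [partner]) (kL = 7.40 h⁻¹)
    2 substrate → self-condensation product (k = 0.0960 M⁻¹ h⁻¹)

The order comes out teal > blue > red > ochre > violet, with teal at 45.3% and violet at 19.3%, so my rule stood 2 points high at teal and level at violet. At 1.00 h, partner stands at 0.0811 M in teal and 0.0460 M in violet, both below the saturation value of 110 mM. Put the rule on a further flask like teal with 0.20 M substrate, further below theta's charge: it says 78.9%, and that flask holds 55.9%.

All runs are calculated on assumed constants; scatter was added.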